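**Retrosynthetic overview**
1. Target 28 comes from macrocyclic epoxy alcohol 23 by ester reduction, C4 acylation and desilylation. The 11-membered ring is closed last, at C3–C4, by a ligand-controlled Ni/Cr coupling of an E-alkenyl iodide with an epoxy aldehyde, which also sets C4.
2. The open-chain precursor comes from cross-metathesis (C9=C10) of allyl cyclohexene 9 with epoxy acrylate 15. C5/C6 come from a Sharpless epoxidation; 15 is made from 6-methylhept-5-en-2-one.
3. Ozonolysis of the cyclohexene ring unmasks two groups at once: the C2 aldehyde (→ alkenyl iodide) and the side-chain carbinol with its methyl ketone (→ isopropenyl).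
4. The cyclohexene comes from p-cresol. Oxidative dearomatization with allylsilane builds the quaternary carbon as an achiral dienone; enantioselective reduction of one of its two enantiotopic enones sets C1. A CBS reduction then sets C3'.
5. Ring order: oxirane (East piece) → temporary six-membered ring from the arene (cut open in step 12) → 11-membered carbocycle (step 16).

Assumption: the target is taken as drawn, (1S,2E,4R,5R,6S,9E) in the ring and 3'S in the side chain, with ring locants C1 = quaternary carbon, C2=C3 = disubstituted alkene, C4 = acyloxy carbon, C5/C6 = epoxide (C5 methylated), C9=C10 = trisubstituted alkene (C9 bears CH2OH), C11 = ring CH2; side-chain carbons are primed.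

**Route**

Step 1
Reactants: 1 4-methylphenol (p-cresol); 2 allyltrimethylsilane
Product: 4 4-methyl-4-(prop-2-en-1-yl)cyclohexa-2,5-dien-1-one, via aryloxyiodane 3 (not isolated)
Conditions: PhI(OAc)2 (1.1 equiv), 2 (5 equiv), (CF3)2CHOH, −20 → 0 °C
Reagents that add atoms: none
Why: Oxidative dearomatization (oxidative Hosomi–Sakurai allylation): the hypervalent iodine reagent turns the phenol into a phenoxenium-type cation that the allylsilane traps at the methyl-bearing para carbon, giving a non-enolizable, achiral dienone that already holds the future C1 quaternary carbon flanked by two enantiotopic enone arms.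

Step 2
Reactants: 4 4-methyl-4-(prop-2-en-1-yl)cyclohexa-2,5-dien-1-one
Product: 5 (4S)-4-methyl-4-(prop-2-en-1-yl)cyclohex-2-en-1-one
Conditions: Cu(OAc)2·H2O (5 mol%), DTBM-SEGPHOS (5.5 mol%, the enantiomer that delivers the S enone), (EtO)2MeSiH (1.1 equiv), t-BuOH (1.1 equiv), toluene, −40 °C
Reagents that add atoms: none
Why: Desymmetrization by ligand-controlled copper hydride 1,4-reduction: the chiral bisphosphine–CuH reduces only one of the two enantiotopic enone C=C bonds, which turns the quaternary carbon into a stereocentre (S wanted; the sense of induction is assigned from the first run) and keeps one enone for later use.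

Step 3
Reactants: 5 (4S)-4-methyl-4-(prop-2-en-1-yl)cyclohex-2-en-1-one
Product: 6 (4S)-2-iodo-4-methyl-4-(prop-2-en-1-yl)cyclohex-2-en-1-one
Conditions: I2 (2 equiv), pyridine, DMAP (cat.), CH2Cl2, rt
Reagents that add atoms: iodine, II
Why: Johnson α-iodination (pyridine conjugate addition, iodination of the enolate, elimination) puts iodine on the only enone α-carbon and leaves the isolated allyl group and the stereocentre alone.

Step 4
Reactants: 6 (4S)-2-iodo-4-methyl-4-(prop-2-en-1-yl)cyclohex-2-en-1-one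
Product: 7 (4S)-2,4-dimethyl-4-(prop-2-en-1-yl)cyclohex-2-en-1-one
Conditions: MeB(OH)2 (2 equiv), Pd(dppf)Cl2 (5 mol%), K2CO3, dioxane/H2O, 80 °C
Reagents that add atoms: methylboronic acid, CB(O)O
Why: Suzuki–Miyaura methylation of the activated α-iodoenone (oxidative addition to zerovalent palladium, transmetalation, reductive elimination) installs the methyl group that becomes the isopropenyl methyl; no stereocentre is touched.

Step 5
Reactants: 7 (4S)-2,4-dimethyl-4-(prop-2-en-1-yl)cyclohex-2-en-1-one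
Product: 8 (1S,4S)-2,4-dimethyl-4-(prop-2-en-1-yl)cyclohex-2-en-1-ol
Conditions: (R)-2-methyl-CBS-oxazaborolidine (0.2 equiv), catecholborane (1.5 equiv), toluene, −78 °C; then MeOH, aq. NaOH
Reagents that add atoms: none
Why: Corey–Bakshi–Shibata reduction: the α-methylated alkenyl side acts as the large group, so the (R)-catalyst delivers hydride to give the 1S carbinol (the future C3') under reagent control, while catecholborane at −78 °C neither hydroborates the allyl group nor reduces 1,4.

Step 6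
Reactants: 8 (1S,4S)-2,4-dimethyl-4-(prop-2-en-1-yl)cyclohex-2-en-1-ol
Product: 9 tert-butyl{[(1S,4S)-2,4-dimethyl-4-(prop-2-en-1-yl)cyclohex-2-en-1-yl]oxy}dimethylsilane
Conditions: TBSCl, imidazole, DMF, rt
Reagents that add atoms: tert-butyldimethylsilyl chloride, CC(C)(C)[Si](C)(C)Cl
Why: Standard silylation protects the future C3' hydroxyl until the last step.

Step 7
Reactants: 10 6-methylhept-5-en-2-one
Product: 12 6-methylhepta-1,5-dien-2-yl trifluoromethanesulfonate, via lithium enolate 11 (not isolated)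
Conditions: LiN(iPr)2, THF, −78 °C; then PhNTf2, −78 → 0 °C
Reagents that add atoms: N-phenylbis(trifluoromethanesulfonimide), O=S(=O)(N(c1ccccc1)S(=O)(=O)C(F)(F)F)C(F)(F)F
Why: Kinetic deprotonation of the methyl ketone on its methyl side and O-triflation of the enolate give the 2-triflyloxy-1-alkene regioselectively.

Step 8
Reactants: 12 6-methylhepta-1,5-dien-2-yl trifluoromethanesulfonate
Product: 13 methyl 6-methyl-2-methylidenehept-5-enoate
Conditions: Pd(OAc)2 (3 mol%), PPh3 (6 mol%), CO (1 atm), MeOH, Et3N, DMF, rt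
Reagents that add atoms: carbon monoxide, [C-]#[O+]; methanol, CO
Why: Palladium-catalysed methoxycarbonylation of the alkenyl triflate (oxidative addition, CO insertion, methanolysis) gives the 2-substituted acrylate whose carbonyl carbon becomes the C9 hydroxymethyl carbon.

Step 9
Reactants: 13 methyl 6-methyl-2-methylidenehept-5-enoate
Product: 14 methyl (5E)-7-hydroxy-6-methyl-2-methylidenehept-5-enoate
Conditions: SeO2 (0.3 equiv), t-BuOOH (3 equiv), salicylic acid (cat.), CH2Cl2, rt
Reagents that add atoms: tert-butyl hydroperoxide, CC(C)(C)OO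
Why: Sharpless SeO2/t-BuOOH allylic oxidation (ene reaction, then [2,3]-shift) hydroxylates only the E methyl group of the electron-rich trisubstituted alkene, which fixes the E geometry behind the trans epoxide; the acrylate does not react.

Step 10
Reactants: 14 methyl (5E)-7-hydroxy-6-methyl-2-methylidenehept-5-enoate
Product: 15 methyl 4-[(2S,3S)-3-(hydroxymethyl)-3-methyloxiran-2-yl]-2-methylidenebutanoate
Conditions: Ti(OiPr)4 (10 mol%), L-(+)-diethyl tartrate (12 mol%), t-BuOOH (2 equiv), 4 Å MS, CH2Cl2, −20 °C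
Reagents that add atoms: tert-butyl hydroperoxide, CC(C)(C)OO
Why: Sharpless asymmetric epoxidation: with L-(+)-tartrate the E 2-methyl allylic alcohol is epoxidized on the face that gives the (2S,3S)-epoxy alcohol (the future C5 and C6), and the electron-poor acrylate is inert.

Step 11
Reactants: 9 tert-butyl{[(1S,4S)-2,4-dimethyl-4-(prop-2-en-1-yl)cyclohex-2-en-1-yl]oxy}dimethylsilane; 15 methyl 4-[(2S,3S)-3-(hydroxymethyl)-3-methyloxiran-2-yl]-2-methylidenebutanoate
Product: 16 methyl (2E)-4-[(1S,4S)-4-(tert-butyldimethylsilyloxy)-1,3-dimethylcyclohex-2-en-1-yl]-2-{2-[(2S,3S)-3-(hydroxymethyl)-3-methyloxiran-2-yl]ethyl}but-2-enoate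
Conditions: second-generation Hoveyda–Grubbs catalyst (7.5 mol%), 15 (2.5 equiv), CH2Cl2, 40 °C, N2 sparge
Reagents that add atoms: none
Why: Olefin cross-metathesis between the terminal allyl group and the 1,1-disubstituted acrylate (used in excess) gives the thermodynamically preferred E enoate, which puts C8 and C11 cis as in the target; the hindered trisubstituted ring alkene does not take part.

Step 12
Reactants: 16 cross-metathesis product
Product: 18 methyl (2E,5S,8S)-8-(tert-butyldimethylsilyloxy)-5-formyl-2-{2-[(2S,3S)-3-(hydroxymethyl)-3-methyloxiran-2-yl]ethyl}-5-methyl-9-oxodec-2-enoate, via ring ozonide 17 (not isolated)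
Conditions: O3, CH2Cl2, −78 °C (stop at first blue colour); then PPh3, −78 °C → rt
Reagents that add atoms: ozone, [O-][O+]=O
Why: Ozonolysis: ozone attacks the electron-rich trisubstituted ring alkene far faster than the conjugated enoate, and reduction of the ozonide releases the future C2 aldehyde and the side-chain methyl ketone without touching C1 or C3'.

Step 13
Reactants: 18 keto aldehyde
Product: 19 methyl (2E,5S,8S)-8-(tert-butyldimethylsilyloxy)-2-{2-[(2S,3S)-3-(hydroxymethyl)-3-methyloxiran-2-yl]ethyl}-5-[(E)-2-iodoethenyl]-5-methyl-9-oxodec-2-enoate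
Conditions: CrCl2 (8 equiv), CHI3 (3 equiv), THF/1,4-dioxane, 0 °C → rt
Reagents that add atoms: iodoform, C(I)(I)I
Why: Takai olefination (geminal dichromium reagent from CHI3 and divalent chromium) converts the aldehyde, not the ketone, into the E-alkenyl iodide that carries C2 and C3.

Step 14
Reactants: 19 alkenyl iodide ketone
Product: 20 methyl (2E,5S,8S)-8-(tert-butyldimethylsilyloxy)-2-{2-[(2S,3S)-3-(hydroxymethyl)-3-methyloxiran-2-yl]ethyl}-5-[(E)-2-iodoethenyl]-5,9-dimethyldeca-2,9-dienoate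
Conditions: Ph3PCH3Br (3 equiv), KN(SiMe3)2 (2.9 equiv), THF, 0 °C; add 19 at −78 → 0 °C
Reagents that add atoms: methyltriphenylphosphonium bromide, C[P+](c1ccccc1)(c1ccccc1)c1ccccc1.[Br-]
Why: Wittig methylenation of the only ketone gives the isopropenyl group, the extra ylide merely deprotonating the free alcohol.

Step 15
Reactants: 20 epoxy alcohol
Product: 21 methyl (2E,5S,8S)-8-(tert-butyldimethylsilyloxy)-2-{2-[(2S,3R)-3-formyl-3-methyloxiran-2-yl]ethyl}-5-[(E)-2-iodoethenyl]-5,9-dimethyldeca-2,9-dienoate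
Conditions: TEMPO (10 mol%), PhI(OAc)2 (1.2 equiv), CH2Cl2, rt
Reagents that add atoms: none
Why: TEMPO/PhI(OAc)2 oxidation (oxoammonium) takes the primary epoxy alcohol to the aldehyde under near-neutral conditions that spare the epoxide and the alkenyl iodide (the oxirane label changes from 3S to 3R by priority only).

Step 16
Reactants: 21 epoxy aldehyde alkenyl iodide
Product: 23 methyl (1S,2E,4R,5S,6S,9E)-1-[(3S)-3-(tert-butyldimethylsilyloxy)-4-methylpent-4-en-1-yl]-5,6-epoxy-4-hydroxy-1,5-dimethylcycloundeca-2,9-diene-9-carboxylate, via alkenylchromium species 22 (not isolated)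
Conditions: CrCl2 (8 equiv), NiCl2 (0.1 equiv), N-[2-(4-isopropyl-4,5-dihydrooxazol-2-yl)-6-methylphenyl]methanesulfonamide (9 equiv, used as whichever enantiomer delivers the 4R alcohol), Et3N (9 equiv), THF, rt, slow addition of 21 to 1 mM
Reagents that add atoms: none
Why: Nozaki–Hiyama–Kishi macrocyclization: oxidative addition of the alkenyl iodide to zerovalent nickel, transmetalation to trivalent chromium and addition to the aldehyde close the 11-membered ring with the E alkene retained, and the chiral sulfonamide ligand on chromium selects the aldehyde face so that C4 is R (the first run identifies the appropriate ligand enantiomer).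

Step 17
Reactants: 23 macrocyclic hydroxy ester
Product: 24 (1S,2E,4R,5S,6S,9E)-1-[(3S)-3-(tert-butyldimethylsilyloxy)-4-methylpent-4-en-1-yl]-5,6-epoxy-9-(hydroxymethyl)-1,5-dimethylcycloundeca-2,9-dien-4-ol
Conditions: i-Bu2AlH (4 equiv), CH2Cl2, −78 °C; aq. KNaC4H4O6
Reagents that add atoms: none
Why: i-Bu2AlH reduces the conjugated methyl ester to the primary allylic alcohol at −78 °C, where the epoxide and the alkenes are not attacked.

Step 18
Reactants: 24 macrocyclic diol
Product: 25 (1S,2E,4R,5S,6S,9E)-9-[(tert-butyldimethylsilyloxy)methyl]-1-[(3S)-3-(tert-butyldimethylsilyloxy)-4-methylpent-4-en-1-yl]-5,6-epoxy-1,5-dimethylcycloundeca-2,9-dien-4-ol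
Conditions: TBSCl (1.1 equiv), imidazole, CH2Cl2, 0 °C
Reagents that add atoms: tert-butyldimethylsilyl chloride, CC(C)(C)[Si](C)(C)Cl
Why: Steric differentiation: the primary allylic hydroxyl is silylated, while the hindered secondary C4 hydroxyl next to the fully substituted epoxide carbon is not.

Step 19
Reactants: 25 C4 alcohol; 26 3-methylbut-2-enoyl chloride
Product: 27 (1S,2E,4R,5R,6S,9E)-9-[(tert-butyldimethylsilyloxy)methyl]-1-[(3S)-3-(tert-butyldimethylsilyloxy)-4-methylpent-4-en-1-yl]-5,6-epoxy-1,5-dimethylcycloundeca-2,9-dien-4-yl 3-methylbut-2-enoate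
Conditions: 26 (3 equiv), pyridine, DMAP (0.2 equiv), CH2Cl2, 0 °C → rt
Reagents that add atoms: none
Why: DMAP-catalysed acylation esterifies C4 with retention, and pyridine (not a trialkylamine) avoids deconjugation of the acyl chloride through its vinylketene (the C5 label changes from S to R by priority only).

Step 20
Reactants: 27 bis-silyl ether ester
Product: 28 target, (1S,2E,4R,5R,6S,9E)-5,6-epoxy-9-(hydroxymethyl)-1-[(3S)-3-hydroxy-4-methylpent-4-en-1-yl]-1,5-dimethylcycloundeca-2,9-dien-4-yl 3-methylbut-2-enoate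
Conditions: Bu4NF (3 equiv), THF, 0 °C → rt
Reagents that add atoms: none
Why: Fluoride cleaves both silyl ethers (Si–F bond formation) without touching the ester or the epoxide, and the product SMILES is identical to the target.

**Compound list**
1 | 4-methylphenol (p-cresol) | Cc1ccc(O)cc1 | starting material
2 | allyltrimethylsilane | C=CC[Si](C)(C)C | starting material
3 | acetoxy(4-methylphenoxy)(phenyl)iodane | CC(=O)OI(Oc1ccc(C)cc1)c1ccccc1 | intermediate (not isolated)
4 | 4-methyl-4-(prop-2-en-1-yl)cyclohexa-2,5-dien-1-one | C=CCC1(C)C=CC(=O)C=C1 | intermediate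
5 | (4S)-4-methyl-4-(prop-2-en-1-yl)cyclohex-2-en-1-one | C=CC[C@@]1(C)C=CC(=O)CC1 | intermediate
6 | (4S)-2-iodo-4-methyl-4-(prop-2-en-1-yl)cyclohex-2-en-1-one | C=CC[C@@]1(C)C=C(I)C(=O)CC1 | intermediate
7 | (4S)-2,4-dimethyl-4-(prop-2-en-1-yl)cyclohex-2-en-1-one | C=CC[C@@]1(C)C=C(C)C(=O)CC1 | intermediate
8 | (1S,4S)-2,4-dimethyl-4-(prop-2-en-1-yl)cyclohex-2-en-1-ol | C=CC[C@@]1(C)C=C(C)[C@@H](O)CC1 | intermediate
9 | tert-butyl{[(1S,4S)-2,4-dimethyl-4-(prop-2-en-1-yl)cyclohex-2-en-1-yl]oxy}dimethylsilane | C=CC[C@@]1(C)C=C(C)[C@@H](O[Si](C)(C)C(C)(C)C)CC1 | intermediate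
10 | 6-methylhept-5-en-2-one | CC(=O)CCC=C(C)C | starting material
11 | lithium 6-methylhepta-1,5-dien-2-olate | [Li+].[O-]C(=C)CCC=C(C)C | intermediate (not isolated)
12 | 6-methylhepta-1,5-dien-2-yl trifluoromethanesulfonate | C=C(CCC=C(C)C)OS(=O)(=O)C(F)(F)F | intermediate
13 | methyl 6-methyl-2-methylidenehept-5-enoate | C=C(CCC=C(C)C)C(=O)OC | intermediate
14 | methyl (5E)-7-hydroxy-6-methyl-2-methylidenehept-5-enoate | C=C(CC/C=C(\C)CO)C(=O)OC | intermediate
15 | methyl 4-[(2S,3S)-3-(hydroxymethyl)-3-methyloxiran-2-yl]-2-methylidenebutanoate | C=C(CC[C@@H]1O[C@@]1(C)CO)C(=O)OC | intermediate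
16 | methyl (2E)-4-[(1S,4S)-4-(tert-butyldimethylsilyloxy)-1,3-dimethylcyclohex-2-en-1-yl]-2-{2-[(2S,3S)-3-(hydroxymethyl)-3-methyloxiran-2-yl]ethyl}but-2-enoate | COC(=O)/C(CC[C@@H]1O[C@@]1(C)CO)=C/C[C@@]2(C)C=C(C)[C@@H](O[Si](C)(C)C(C)(C)C)CC2 | intermediate
17 | ring ozonide of 16 (1,2,4-trioxolane across the former ring C2=C3; both trioxolane carbons as a mixture) | COC(=O)/C(CC[C@@H]1O[C@@]1(C)CO)=C/C[C@]2(C)CC[C@H](O[Si](C)(C)C(C)(C)C)C3(C)OOC2O3 | intermediate (not isolated)
18 | methyl (2E,5S,8S)-8-(tert-butyldimethylsilyloxy)-5-formyl-2-{2-[(2S,3S)-3-(hydroxymethyl)-3-methyloxiran-2-yl]ethyl}-5-methyl-9-oxodec-2-enoate | CC(=O)[C@@H](O[Si](C)(C)C(C)(C)C)CC[C@](C)(C=O)C/C=C(/C(=O)OC)CC[C@@H]1O[C@@]1(C)CO | intermediate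
19 | methyl (2E,5S,8S)-8-(tert-butyldimethylsilyloxy)-2-{2-[(2S,3S)-3-(hydroxymethyl)-3-methyloxiran-2-yl]ethyl}-5-[(E)-2-iodoethenyl]-5-methyl-9-oxodec-2-enoate | CC(=O)[C@@H](O[Si](C)(C)C(C)(C)C)CC[C@](C)(/C=C/I)C/C=C(/C(=O)OC)CC[C@@H]1O[C@@]1(C)CO | intermediate
20 | methyl (2E,5S,8S)-8-(tert-butyldimethylsilyloxy)-2-{2-[(2S,3S)-3-(hydroxymethyl)-3-methyloxiran-2-yl]ethyl}-5-[(E)-2-iodoethenyl]-5,9-dimethyldeca-2,9-dienoate | C=C(C)[C@@H](O[Si](C)(C)C(C)(C)C)CC[C@](C)(/C=C/I)C/C=C(/C(=O)OC)CC[C@@H]1O[C@@]1(C)CO | intermediate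
21 | methyl (2E,5S,8S)-8-(tert-butyldimethylsilyloxy)-2-{2-[(2S,3R)-3-formyl-3-methyloxiran-2-yl]ethyl}-5-[(E)-2-iodoethenyl]-5,9-dimethyldeca-2,9-dienoate | C=C(C)[C@@H](O[Si](C)(C)C(C)(C)C)CC[C@](C)(/C=C/I)C/C=C(/C(=O)OC)CC[C@@H]1O[C@@]1(C)C=O | intermediate
22 | alkenylchromium species from 21 (C–I replaced by C–CrCl2; ligand and solvent on chromium omitted) | C=C(C)[C@@H](O[Si](C)(C)C(C)(C)C)CC[C@](C)(/C=C/[Cr](Cl)Cl)C/C=C(/C(=O)OC)CC[C@@H]1O[C@@]1(C)C=O | intermediate (not isolated)
23 | methyl (1S,2E,4R,5S,6S,9E)-1-[(3S)-3-(tert-butyldimethylsilyloxy)-4-methylpent-4-en-1-yl]-5,6-epoxy-4-hydroxy-1,5-dimethylcycloundeca-2,9-diene-9-carboxylate | C=C(C)[C@@H](O[Si](C)(C)C(C)(C)C)CC[C@]1(C)/C=C/[C@@H](O)[C@]2(C)O[C@H]2CC/C(C(=O)OC)=C\C1 | intermediate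
24 | (1S,2E,4R,5S,6S,9E)-1-[(3S)-3-(tert-butyldimethylsilyloxy)-4-methylpent-4-en-1-yl]-5,6-epoxy-9-(hydroxymethyl)-1,5-dimethylcycloundeca-2,9-dien-4-ol | C=C(C)[C@@H](O[Si](C)(C)C(C)(C)C)CC[C@]1(C)/C=C/[C@@H](O)[C@]2(C)O[C@H]2CC/C(CO)=C\C1 | intermediate
25 | (1S,2E,4R,5S,6S,9E)-9-[(tert-butyldimethylsilyloxy)methyl]-1-[(3S)-3-(tert-butyldimethylsilyloxy)-4-methylpent-4-en-1-yl]-5,6-epoxy-1,5-dimethylcycloundeca-2,9-dien-4-ol | C=C(C)[C@@H](O[Si](C)(C)C(C)(C)C)CC[C@]1(C)/C=C/[C@@H](O)[C@]2(C)O[C@H]2CC/C(CO[Si](C)(C)C(C)(C)C)=C\C1 | intermediate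
26 | 3-methylbut-2-enoyl chloride | CC(C)=CC(=O)Cl | starting material
27 | (1S,2E,4R,5R,6S,9E)-9-[(tert-butyldimethylsilyloxy)methyl]-1-[(3S)-3-(tert-butyldimethylsilyloxy)-4-methylpent-4-en-1-yl]-5,6-epoxy-1,5-dimethylcycloundeca-2,9-dien-4-yl 3-methylbut-2-enoate | C=C(C)[C@@H](O[Si](C)(C)C(C)(C)C)CC[C@]1(C)/C=C/[C@@H](OC(=O)C=C(C)C)[C@]2(C)O[C@H]2CC/C(CO[Si](C)(C)C(C)(C)C)=C\C1 | intermediate
28 | (1S,2E,4R,5R,6S,9E)-5,6-epoxy-9-(hydroxymethyl)-1-[(3S)-3-hydroxy-4-methylpent-4-en-1-yl]-1,5-dimethylcycloundeca-2,9-dien-4-yl 3-methylbut-2-enoate | C=C(C)[C@@H](O)CC[C@]1(C)/C=C/[C@@H](OC(=O)C=C(C)C)[C@]2(C)O[C@H]2CC/C(CO)=C\C1 | target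

**Step count**
Total: 20 steps. Longest linear sequence: 16 steps (steps 1–6, then 11–20); steps 7–10 make the East piece.

**The three steps most likely to fail**

Step 16 (ring closure and C4 configuration). The ring may close but with poor ligand control at C4; the target needs the hydroxyl threo to the epoxide oxygen, which simple chelation models do not favour. The fallback sets out from 21. The Ni/Cr cyclization is run without the chiral ligand (CrCl2, NiCl2, DMSO, high dilution), giving 23 mixed with its C4 epimer, methyl (1S,2E,4S,5S,6S,9E)-1-[(3S)-3-(tert-butyldimethylsilyloxy)-4-methylpent-4-en-1-yl]-5,6-epoxy-4-hydroxy-1,5-dimethylcycloundeca-2,9-diene-9-carboxylate F3. The mixture is oxidized (Dess–Martin periodinane) to the single epoxy enone, the 4-oxo compound F4. Chelation-controlled reduction with Zn(BH4)2 in Et2O then gives only the erythro alcohol F3. i-Bu2AlH reduction gives the 4S diol F5, and TBSCl/imidazole gives the 4S primary silyl ether F6. A Mitsunobu esterification (PPh3, diisopropyl azodicarboxylate, 3-methylbut-2-enoic acid, toluene) inverts C4 and brings the route back at 27.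

Step 2 (enantioselectivity). The copper hydride must tell methyl from allyl on the carbon next to the one it attacks, so the ee may be low. The fallback sets out from 4 and comes back at 5 by a biocatalytic desymmetrization. A flavin ene-reductase of the old-yellow-enzyme family (YqjM or OPR3, NADP+, glucose, glucose dehydrogenase, buffer, 30 °C) reduces one enantiotopic C=C through active-site binding rather than ligand sterics. The enzyme or mutant that gives the S enone is picked by screening. This fallback makes no new compound (F0).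

Step 1 (dearomatization). Unblocked p-cresol may give ortho attack or over-oxidation and a low yield of 4. The fallback sets out from 1 and uses removable blocking groups. Bromination (Br2, AcOH) gives 2,6-dibromo-4-methylphenol F1. The same PhI(OAc)2/allylsilane dearomatization, now limited to the para carbon, gives 2,6-dibromo-4-methyl-4-(prop-2-en-1-yl)cyclohexa-2,5-dien-1-one F2. Palladium-catalysed formate reduction of the two alkenyl bromides (Pd(OAc)2, PPh3, HCO2H, Et3N, DMF, 50 °C) brings the route back at 4.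

**Further compounds**
F1 | step 1 | 2,6-dibromo-4-methylphenol | Cc1cc(Br)c(O)c(Br)c1
F2 | step 1 | 2,6-dibromo-4-methyl-4-(prop-2-en-1-yl)cyclohexa-2,5-dien-1-one | C=CCC1(C)C=C(Br)C(=O)C(Br)=C1
F0 | step 2 | none | none
F3 | step 16 | methyl (1S,2E,4S,5S,6S,9E)-1-[(3S)-3-(tert-butyldimethylsilyloxy)-4-methylpent-4-en-1-yl]-5,6-epoxy-4-hydroxy-1,5-dimethylcycloundeca-2,9-diene-9-carboxylate | C=C(C)[C@@H](O[Si](C)(C)C(C)(C)C)CC[C@]1(C)/C=C/[C@H](O)[C@]2(C)O[C@H]2CC/C(C(=O)OC)=C\C1
F4 | step 16 | methyl (1S,2E,5R,6S,9E)-1-[(3S)-3-(tert-butyldimethylsilyloxy)-4-methylpent-4-en-1-yl]-5,6-epoxy-1,5-dimethyl-4-oxocycloundeca-2,9-diene-9-carboxylate | C=C(C)[C@@H](O[Si](C)(C)C(C)(C)C)CC[C@]1(C)/C=C/C(=O)[C@]2(C)O[C@H]2CC/C(C(=O)OC)=C\C1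
F5 | step 16 | (1S,2E,4S,5S,6S,9E)-1-[(3S)-3-(tert-butyldimethylsilyloxy)-4-methylpent-4-en-1-yl]-5,6-epoxy-9-(hydroxymethyl)-1,5-dimethylcycloundeca-2,9-dien-4-ol | C=C(C)[C@@H](O[Si](C)(C)C(C)(C)C)CC[C@]1(C)/C=C/[C@H](O)[C@]2(C)O[C@H]2CC/C(CO)=C\C1
F6 | step 16 | (1S,2E,4S,5S,6S,9E)-9-[(tert-butyldimethylsilyloxy)methyl]-1-[(3S)-3-(tert-butyldimethylsilyloxy)-4-methylpent-4-en-1-yl]-5,6-epoxy-1,5-dimethylcycloundeca-2,9-dien-4-ol | C=C(C)[C@@H](O[Si](C)(C)C(C)(C)C)CC[C@]1(C)/C=C/[C@H](O)[C@]2(C)O[C@H]2CC/C(CO[Si](C)(C)C(C)(C)C)=C\C1
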